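## Retrosynthetic overview

1. The target is disconnected (ester cleavage, Mitsunobu C–O bond) to umbelliferone and a 2-(hydroxymethyl)cyclohex-3-ene. The H/CH2OH pair on C2 is traced back (formate hydrogenolysis of an alkenyl oxirane, methylene transfer) to the C2 ketone of a 2-methylcyclohex-2-enone.
2. The cyclohexenone comes by dehydrogenation from the cyclohexanone, which comes from the key one-carbon ring enlargement. CH–CH3 from diazoethane is stitched between the C=O carbon and the α-CH2 of a cyclopentanone, and the new C3–C4 bond closes the six-membered ring.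
3. Enabling feature (locants of the target ring: C1 quaternary, C2 CH(CH2OAr), C3 =C(CH3), C4 =CH, C5 CH2, C6 CH-isopropenyl): C3 sits between C4 and C2, and C2 is flanked on its other side by fully substituted C1. Without C3, atoms C1, C2, C4, C5 and C6 form a cyclopentanone in which only C4 can migrate or enolise.
4. The cyclopentanone comes from 2-methylcyclopent-2-enone. Enantioselective conjugate isopropenylation sets C6. Michael addition of the stored enolate to tert-butyl acrylate, anti to isopropenyl, sets quaternary C1.
5. Ring order: five-membered template (bought), then the cyclohexene ring (key step), then a temporary spiro-oxirane (made and opened again). The coumarin rings arrive intact with umbelliferone.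

Key step: step 3

Remark: in step 1 the antipode of the ferrocenyl diphosphine is taken that gives the (3R) silyl enol ether. Locants C1–C6 in the Why lines are those of the target ring defined above.

## Route

Step 1
Reactants: 1 2-methylcyclopent-2-en-1-one; 2 prop-1-en-2-ylmagnesium bromide
Product: 3 {[(3R)-2-methyl-3-(prop-1-en-2-yl)cyclopent-1-en-1-yl]oxy}trimethylsilane
Conditions: CuBr·SMe2 (5 mol %), Rev-JosiPhos-type ferrocenyl diphosphine (6 mol %), t-BuOMe, −75 °C; then TMSCl, Et3N, HMPA, −75 → 0 °C
Reagents that add atoms: chlorotrimethylsilane, C[Si](C)(C)Cl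
Why: Copper-catalysed enantioselective conjugate addition of a Grignard reagent to an α-substituted cyclic enone, in which the chiral diphosphine–copper complex selects the enone face and so sets C6, while O-silylation stores the regiodefined tetrasubstituted enolate.

Step 2
Reactants: 3 {[(3R)-2-methyl-3-(prop-1-en-2-yl)cyclopent-1-en-1-yl]oxy}trimethylsilane; 4 tert-butyl acrylate
Product: 6 tert-butyl 3-[(1R,5R)-1-methyl-2-oxo-5-(prop-1-en-2-yl)cyclopentyl]propanoate, via lithium enolate 5 (not isolated)
Conditions: MeLi, THF, 0 °C; 4, −78 °C; then H2O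
Reagents that add atoms: none
Why: Cleavage of the silyl enol ether with MeLi releases the tetrasubstituted lithium enolate, whose Michael addition to the acrylate should occur on the ring face opposite the neighbouring isopropenyl group, which sets quaternary C1 with the propanoate chain trans and the methyl cis to isopropenyl.

Step 3
Reactants: 6 tert-butyl 3-[(1R,5R)-1-methyl-2-oxo-5-(prop-1-en-2-yl)cyclopentyl]propanoate
Product: 8 tert-butyl 3-[(1R,6R)-1,3-dimethyl-2-oxo-6-(prop-1-en-2-yl)cyclohexyl]propanoate (both C3 epimers), via diazonium alkoxide 7 (not isolated)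
Conditions: CH3CHN2 (Et2O solution from N-ethyl-N-nitrosourea, aq KOH, 0 °C), Sc(OTf)3 (10 mol %), toluene, −78 → 0 °C
Reagents that add atoms: N-ethyl-N-nitrosourea (source of diazoethane), CCN(N=O)C(N)=O
Why: Lewis-acid-catalysed diazoalkane–ketone homologation (Büchner–Curtius–Schlotterbeck reaction, the direct form of a Tiffeneau–Demjanov ring enlargement): the nucleophilic carbon of diazoethane (future C3 with its methyl) adds to the Sc(OTf)3-activated carbonyl carbon (future C2) to give 7, and loss of N2 is coupled to a 1,2-shift of the ring CH2 (future C4) from C2 to C3, so that the C3–C4 bond is made while the temporary C2–C4 bond of the template is given up. The closest precedent is the one-carbon enlargement of 2,2-disubstituted cyclopentanones such as 17-oxo steroids, which likewise end with the carbonyl next to the quaternary carbon. The six-membered ring is closed by ring enlargement (five to six through a 1,2-alkyl shift), not by an exo or endo cyclisation of an open chain. One new stereocentre (C3) arises without control and needs none, because step 4 turns both epimers into the same sp2 carbon, while C1 and C6 are spectators that cannot epimerise. The step needs migration of CH2 and not of quaternary C1, and the substrate secures this: in 7 the conformer with N2+ antiperiplanar to the C2–CH2 bond keeps the methyl group away from fully substituted C1. It also needs a single insertion and chemoselectivity: product 8 (carbonyl between a quaternary and a tertiary carbon) should be far less reactive than 6, and the tert-butyl ester and the unactivated 1,1-disubstituted alkene do not react with diazoethane at low temperature.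

Step 4
Reactants: 8 tert-butyl 3-[(1R,6R)-1,3-dimethyl-2-oxo-6-(prop-1-en-2-yl)cyclohexyl]propanoate
Product: 9 tert-butyl 3-[(1R,6R)-1,3-dimethyl-2-oxo-6-(prop-1-en-2-yl)cyclohex-3-en-1-yl]propanoate
Conditions: IBX (2 equiv), DMSO, 70 °C
Reagents that add atoms: none
Why: IBX dehydrogenation of a ketone through its enol, in which C1 carries no hydrogen so that only C3–H and C4–H can be lost, which should funnel both C3 epimers of 8 into the single C3=C4 enone.

Step 5
Reactants: 9 tert-butyl 3-[(1R,6R)-1,3-dimethyl-2-oxo-6-(prop-1-en-2-yl)cyclohex-3-en-1-yl]propanoate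
Product: 10 tert-butyl 3-[(3R,4R,5R)-4,8-dimethyl-5-(prop-1-en-2-yl)-1-oxaspiro[2.5]oct-7-en-4-yl]propanoate
Conditions: Me3SI, NaH, DMSO–THF, 0 → 25 °C
Reagents that add atoms: trimethylsulfonium iodide, C[S+](C)C.[I-]
Why: Corey–Chaykovsky epoxidation (1,2-methylene transfer from the unstabilised sulfonium ylide to the enone carbonyl), in which axial attack on the face opposite the axial C1 methyl group should place the new CH2 trans and the oxirane oxygen cis to that methyl and so fix the spiro centre C2.

Step 6
Reactants: 10 tert-butyl 3-[(3R,4R,5R)-4,8-dimethyl-5-(prop-1-en-2-yl)-1-oxaspiro[2.5]oct-7-en-4-yl]propanoate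
Product: 11 tert-butyl 3-[(1R,2R,6R)-2-(hydroxymethyl)-1,3-dimethyl-6-(prop-1-en-2-yl)cyclohex-3-en-1-yl]propanoate
Conditions: Pd2(dba)3·CHCl3 (2.5 mol %), n-Bu3P (10 mol %), HCO2H, Et3N, THF, 25–40 °C
Reagents that add atoms: none
Why: Palladium-catalysed formate hydrogenolysis of an alkenyl oxirane, in which zerovalent palladium opens the allylic C2–O bond with inversion and the hydride from the palladium formate is delivered from the metal face to the more substituted allyl terminus C2, which should give the homoallylic alcohol with net inversion at C2 (H trans, CH2OH cis to the C1 methyl) and leave the C3=C4 double bond in place.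

Step 7
Reactants: 11 tert-butyl 3-[(1R,2R,6R)-2-(hydroxymethyl)-1,3-dimethyl-6-(prop-1-en-2-yl)cyclohex-3-en-1-yl]propanoate; 12 umbelliferone (7-hydroxy-2H-chromen-2-one)
Product: 13 tert-butyl 3-[(1R,2R,6R)-1,3-dimethyl-2-{[(2-oxo-2H-chromen-7-yl)oxy]methyl}-6-(prop-1-en-2-yl)cyclohex-3-en-1-yl]propanoate
Conditions: PPh3, DIAD, THF, 0 → 40 °C
Reagents that add atoms: none
Why: Mitsunobu etherification of a primary alcohol with an acidic phenol, which forms the aryl ether at the CH2 carbon and touches none of the three stereocentres.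

Step 8
Reactants: 13 tert-butyl 3-[(1R,2R,6R)-1,3-dimethyl-2-{[(2-oxo-2H-chromen-7-yl)oxy]methyl}-6-(prop-1-en-2-yl)cyclohex-3-en-1-yl]propanoate
Product: 15 3-[(1R,2R,6R)-1,3-dimethyl-2-{[(2-oxo-2H-chromen-7-yl)oxy]methyl}-6-(prop-1-en-2-yl)cyclohex-3-en-1-yl]propanoic acid (target), via trimethylsilyl ester 14 (not isolated)
Conditions: TMSOTf, 2,6-lutidine, CH2Cl2, 0 °C; then H2O
Reagents that add atoms: none
Why: Buffered silyl-triflate cleavage of a tert-butyl ester (loss of 2-methylpropene, then hydrolysis of the silyl ester), which avoids free strong acid and should therefore spare the isopropenyl group, the ring alkene, the coumarin lactone and all stereocentres.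

## Compound list

1 | 2-methylcyclopent-2-en-1-one | CC1=CCCC1=O | starting material
2 | prop-1-en-2-ylmagnesium bromide | C=C(C)[Mg]Br | starting material
3 | {[(3R)-2-methyl-3-(prop-1-en-2-yl)cyclopent-1-en-1-yl]oxy}trimethylsilane | C=C(C)[C@H]1CCC(O[Si](C)(C)C)=C1C | intermediate
4 | tert-butyl acrylate | C=CC(=O)OC(C)(C)C | starting material
5 | lithium (3R)-2-methyl-3-(prop-1-en-2-yl)cyclopent-1-en-1-olate | C=C(C)[C@H]1CCC([O-])=C1C.[Li+] | intermediate
6 | tert-butyl 3-[(1R,5R)-1-methyl-2-oxo-5-(prop-1-en-2-yl)cyclopentyl]propanoate | C=C(C)[C@H]1CCC(=O)[C@]1(C)CCC(=O)OC(C)(C)C | intermediate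
7 | diazonium alkoxide from addition of diazoethane to the ketone of 6 (carbinol and CH–CH3 centres undefined) | C=C(C)[C@H]1CCC([O-])(C(C)[N+]#N)[C@]1(C)CCC(=O)OC(C)(C)C | intermediate
8 | tert-butyl 3-[(1R,6R)-1,3-dimethyl-2-oxo-6-(prop-1-en-2-yl)cyclohexyl]propanoate (both C3 epimers) | C=C(C)[C@H]1CCC(C)C(=O)[C@]1(C)CCC(=O)OC(C)(C)C | intermediate
9 | tert-butyl 3-[(1R,6R)-1,3-dimethyl-2-oxo-6-(prop-1-en-2-yl)cyclohex-3-en-1-yl]propanoate | C=C(C)[C@H]1CC=C(C)C(=O)[C@]1(C)CCC(=O)OC(C)(C)C | intermediate
10 | tert-butyl 3-[(3R,4R,5R)-4,8-dimethyl-5-(prop-1-en-2-yl)-1-oxaspiro[2.5]oct-7-en-4-yl]propanoate | C=C(C)[C@H]1CC=C(C)[C@]2(CO2)[C@]1(C)CCC(=O)OC(C)(C)C | intermediate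
11 | tert-butyl 3-[(1R,2R,6R)-2-(hydroxymethyl)-1,3-dimethyl-6-(prop-1-en-2-yl)cyclohex-3-en-1-yl]propanoate | C=C(C)[C@H]1CC=C(C)[C@@H](CO)[C@]1(C)CCC(=O)OC(C)(C)C | intermediate
12 | umbelliferone (7-hydroxy-2H-chromen-2-one) | O=c1ccc2ccc(O)cc2o1 | starting material
13 | tert-butyl 3-[(1R,2R,6R)-1,3-dimethyl-2-{[(2-oxo-2H-chromen-7-yl)oxy]methyl}-6-(prop-1-en-2-yl)cyclohex-3-en-1-yl]propanoate | C=C(C)[C@H]1CC=C(C)[C@@H](COc2ccc3ccc(=O)oc3c2)[C@]1(C)CCC(=O)OC(C)(C)C | intermediate
14 | trimethylsilyl 3-[(1R,2R,6R)-1,3-dimethyl-2-{[(2-oxo-2H-chromen-7-yl)oxy]methyl}-6-(prop-1-en-2-yl)cyclohex-3-en-1-yl]propanoate | C=C(C)[C@H]1CC=C(C)[C@@H](COc2ccc3ccc(=O)oc3c2)[C@]1(C)CCC(=O)O[Si](C)(C)C | intermediate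
15 | 3-[(1R,2R,6R)-1,3-dimethyl-2-{[(2-oxo-2H-chromen-7-yl)oxy]methyl}-6-(prop-1-en-2-yl)cyclohex-3-en-1-yl]propanoic acid | C=C(C)[C@H]1CC=C(C)[C@@H](COc2ccc3ccc(=O)oc3c2)[C@]1(C)CCC(=O)O | target

## Step count and risks

Total step count: 8. Longest linear sequence: 8 steps (from 1).

Steps most likely to fail:

**Step 3.** Three things may go wrong. Addition of diazoethane to the carbonyl next to the quaternary carbon may be too slow. The alkoxide may close to an oxirane instead of triggering the shift. The quaternary carbon may migrate in place of the CH2.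

The fallback sets out from 6, comes back at 9, and makes the same ring bond by carbonyl chemistry:
- 6 is hydroxylated at its only enolisable position (KHMDS, then 2-(phenylsulfonyl)-3-phenyloxaziridine) to the α-hydroxy ketone F1.
- EtMgBr/CeCl3 adds to the ketone to give the diol F2.
- NaIO4 cleaves the glycol to the keto aldehyde F3.
- An intramolecular aldol condensation (piperidinium acetate, toluene, reflux) closes the six-membered ring directly to enone 9.

**Step 5.** The basic ylide may deprotonate the enone at its γ-position, or it may fail to reach the carbonyl that lies between a quaternary carbon and a methyl-bearing sp2 carbon.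

The fallback sets out from 9 and comes back at 10. The ylide is replaced by an irreversible carbenoid addition followed by a separate ring closure. Chloromethyllithium (ICH2Cl, MeLi·LiBr, THF, −78 °C) adds to the ketone from the same less hindered face to give the chlorohydrin F4. KOt-Bu then closes F4 to oxirane 10.

**Step 6.** Ionisation of the pseudo-equatorial C–O bond may be slow. Hydride may be delivered to the C4 terminus of the allyl unit. β-Hydride elimination may give a dienol.

The fallback sets out from 10 and comes back at 11, and uses no transition metal. A Meinwald rearrangement (MgBr2·OEt2, CH2Cl2, −20 °C) moves a hydride from the oxirane CH2 to C2 anti to the departing oxygen and gives the β,γ-unsaturated aldehyde F5. NaBH4 in MeOH at 0 °C then reduces F5 to alcohol 11.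

Further compounds
F1 | step 3 | tert-butyl 3-[(1R,5R)-3-hydroxy-1-methyl-2-oxo-5-(prop-1-en-2-yl)cyclopentyl]propanoate | C=C(C)[C@H]1CC(O)C(=O)[C@]1(C)CCC(=O)OC(C)(C)C
F2 | step 3 | tert-butyl 3-[(1R,5R)-2-ethyl-2,3-dihydroxy-1-methyl-5-(prop-1-en-2-yl)cyclopentyl]propanoate | C=C(C)[C@H]1CC(O)C(O)(CC)[C@]1(C)CCC(=O)OC(C)(C)C
F3 | step 3 | tert-butyl (4R)-4-methyl-4-[(3R)-2-methyl-5-oxopent-1-en-3-yl]-5-oxoheptanoate | C=C(C)[C@@H](CC=O)[C@@](C)(CCC(=O)OC(C)(C)C)C(=O)CC
F4 | step 5 | tert-butyl 3-[(1R,2R,6R)-2-(chloromethyl)-2-hydroxy-1,3-dimethyl-6-(prop-1-en-2-yl)cyclohex-3-en-1-yl]propanoate | C=C(C)[C@H]1CC=C(C)[C@](O)(CCl)[C@]1(C)CCC(=O)OC(C)(C)C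
F5 | step 6 | tert-butyl 3-[(1R,2R,6R)-2-formyl-1,3-dimethyl-6-(prop-1-en-2-yl)cyclohex-3-en-1-yl]propanoate | C=C(C)[C@H]1CC=C(C)[C@@H](C=O)[C@]1(C)CCC(=O)OC(C)(C)C
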